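The three new flasks were to be read at 10 min, later than the last earlier reading at 8.00 min, so I needed a number that could be carried forward in time. It also had to show what free base does, and my zero of the scale was a flask in which base does nothing, so that every run gives the same number.

in all of them: electrophile 10 mM
- eta: nucleophile 1.2 equiv; free base 0.85 equiv; scavenger 1.2 equiv; run made earlier
- gamma: nucleophile 1.2 equiv; free base 1.7 equiv; scavenger 1.2 equiv; run made earlier
- beta: nucleophile 1.2 equiv; free base 3.1 equiv; scavenger 1.2 equiv; run made earlier
- winter: nucleophile 1.20 equiv; free base 2.70 equiv; scavenger 1.20 equiv; time 10 min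
- dawn: nucleophile 1.20 equiv; free base 1.20 equiv; scavenger 1.20 equiv; time 10 min
- midnight: nucleophile 1.20 equiv; free base 1.80 equiv; scavenger 1.20 equiv; time 10 min

| run | time / min | electrophile / % | target / % |
|---|---|---|---|
| eta | 0.500 | 96.4 | 3.1 |
| eta | 1.00 | 92.9 | 6.1 |
| eta | 2.00 | 87.5 | 7.2 |
| eta | 4.00 | 75.4 | 8.1 |
| eta | 8.00 | 60.6 | 6.4 |
| gamma | 0.500 | 96.2 | 3.0 |
| gamma | 1.00 | 93.4 | 4.9 |
| gamma | 2.00 | 85.7 | 7.3 |
| gamma | 4.00 | 74.5 | 9.2 |
| gamma | 8.00 | 59.4 | 7.3 |
| beta | 1.33 | 89.9 | 6.6 |
| beta | 3.00 | 80.0 | 8.1 |
| beta | 4.00 | 75.9 | 9.8 |
| beta | 6.00 | 64.6 | 8.2 |
| beta | 8.00 | 58.9 | 7.7 |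

(each reading ± 0.5 percentage points)

* part of the electrophile that has reacted at the end, winter
* part of the electrophile that has reacted at the end, dawn
* part of the electrophile that has reacted at the end, midnight
* what raising the equivalents of free base from its lowest to its highest value here does to the part of the electrophile that has reacted (changes below 5 percentage points count as none) (it falls / it rises / no change)

I counted the electrophile as lost one for one with the nucleophile. The gamma run, with 59.4 % of its electrophile left at 8.00 min, then gave 6.74 M⁻¹ min⁻¹, which I called the pairing constant: the second-order rate constant of that one-for-one loss, read from the electrophile left at a given time. The same reading gave 6.43 M⁻¹ min⁻¹ in the eta run, with the least base of the earlier runs, and 6.88 M⁻¹ min⁻¹ in the beta run, with the most. Carried to 10 min, the gamma constant put the part reacted at 46.4 % in each new flask.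

Then I turned the question round. For base to count, the part reacted had to move by 5 percentage points, and that needed a constant of 8.12 M⁻¹ min⁻¹ at the high end. This is more than the beta reading, although beta carried more base than any new flask. So I expected no change.

The forecast stood close to mine, at 46.5 % for winter, 46.5 % for dawn and 46.5 % for midnight, with no change, holding that free base had “no visible effect on electrophile consumption”.

The flasks gave 46.9 % for winter, 45.6 % for dawn and 46.2 % for midnight, a change of 1.3 points from the lowest base to the highest, so the answer is no change.

    electrophile + target → side product (k = 15.0 M⁻¹ min⁻¹)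
    electrophile + acid set free ⇌ idle adduct, settled at all times (K = 280 M⁻¹)
    acid set free + free base ⇌ salt of the base, settled at all times (K = 24000 M⁻¹)
    nucleophile + acid set free ⇌ protonated nucleophile, settled at all times (K = 53000 M⁻¹)
    target → over-reaction product (k = 0.340 min⁻¹)
    electrophile + nucleophile → acid set free + target (k = 6.00 M⁻¹ min⁻¹)
    acid set free + scavenger → scavenged by-product (k = 48.0 M⁻¹ min⁻¹)

I put the same constant on a neighbour of midnight charged with 0.480 equiv of nucleophile, now the limiting reagent, with the other charges and the time held. The same formula gave 21.4 % reacted, and that flask gave 22.6 %, with 77.4 % of the electrophile left.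

The readings are simulated for an exercise; scatter was added.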